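The route rests on closing ring C'' of the genkwanin half at the O1''–C8a'' bond. C8a'' lies between C8'', which holds the biaryl bond to C6 of the acacetin half, and C4a'', which bears the C4'' ketone; a fluorine on that carbon is therefore activated by the ortho acyl group and can be displaced by the enol oxygen of a 1,3-diketone, which closes the pyranone and fixes the 8''-linkage in one operation. The precursor is a 1-(3-aryl-2-fluoro-4,6-dimethoxyphenyl)-3-(4-benzyloxyphenyl)propane-1,3-dione whose phloroglucinol ring carries benzyl ethers beside the axis and a silyl ether para to it, so that ring C of the acacetin half can later be closed only through the para oxygen.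

Key step: step 6

Remark: the target string defines no configuration for the C6–C8'' axis, so the axis is formed without stereocontrol and all structures are drawn without axial descriptors.

Step 1
Reactants: 1 1-fluoro-3,5-dimethoxybenzene
Product: 2 1-(2-fluoro-4,6-dimethoxyphenyl)ethan-1-one
Conditions: AcCl, AlCl3, CH2Cl2, −10 to 0 °C
Reagents that add atoms: acetyl chloride, CC(=O)Cl
Why: Friedel–Crafts acylation, in which attack beside fluorine (para to one methoxy group, ortho to the other) should be preferred over the carbon wedged between both methoxy groups, as is usual for 5-substituted resorcinol dimethyl ethers, with any minor isomer removed by chromatography.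

Step 2
Reactants: 2 1-(2-fluoro-4,6-dimethoxyphenyl)ethan-1-one
Product: 3 1-(3-bromo-2-fluoro-4,6-dimethoxyphenyl)ethan-1-one
Conditions: NBS, MeCN, 0 °C to rt, dark
Reagents that add atoms: N-bromosuccinimide, O=C1CCC(=O)N1Br
Why: Electrophilic aromatic bromination, expected at C3 because it is para to the 6-methoxy group, ortho to the 4-methoxy group and flanked only by the small fluorine, whereas C5 sits between two methoxy groups, and because ring bromination of this activated arene in MeCN without acid should outrun alpha-bromination of the ketone.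

Step 3
Reactants: 4 3,5-bis(benzyloxy)phenol
Product: 5 [3,5-bis(benzyloxy)phenoxy]triisopropylsilane
Conditions: iPr3SiCl, imidazole, DMF, rt
Reagents that add atoms: chlorotriisopropylsilane, CC(C)[Si](Cl)(C(C)C)C(C)C
Why: Imidazole-promoted silylation of a phenol, which marks the future para oxygen with a bulky, weakly coordinating group that survives organolithium and amide bases and keeps the next metalation away from its neighbours.

Step 4
Reactants: 5 [3,5-bis(benzyloxy)phenoxy]triisopropylsilane; 3 1-(3-bromo-2-fluoro-4,6-dimethoxyphenyl)ethan-1-one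
Product: 8 1-[2',6'-bis(benzyloxy)-2-fluoro-4,6-dimethoxy-4'-(triisopropylsilyloxy)-[1,1'-biphenyl]-3-yl]ethan-1-one, via aryllithium 6 (not isolated), via arylzinc chloride 7 (not isolated)
Conditions: n-BuLi, THF, 0 °C; ZnCl2, THF, 0 °C to rt; then 3, Pd(OAc)2 (3 mol %), RuPhos (6 mol %), THF, 65 °C
Reagents that add atoms: none
Why: Directed ortho-metalation at the only C–H flanked by two coordinating benzyloxy groups, transmetalation to zinc so that the methyl ketone of 3 is tolerated, and Negishi cross-coupling with a bulky dialkylbiarylphosphine ligand of the kind used for biaryls with four ortho substituents.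

Step 5
Reactants: 8 1-[2',6'-bis(benzyloxy)-2-fluoro-4,6-dimethoxy-4'-(triisopropylsilyloxy)-[1,1'-biphenyl]-3-yl]ethan-1-one; 9 4-(benzyloxy)benzoyl chloride
Product: 11 1-[2',6'-bis(benzyloxy)-2-fluoro-4,6-dimethoxy-4'-(triisopropylsilyloxy)-[1,1'-biphenyl]-3-yl]-3-[4-(benzyloxy)phenyl]propane-1,3-dione, via lithium enolate 10 (not isolated)
Conditions: LiN(SiMe3)2 (2.2 equiv), toluene–THF, −78 °C; then 9, −78 to 0 °C; aq NH4Cl
Reagents that add atoms: none
Why: Claisen-type C-acylation of a ketone lithium enolate with an aroyl chloride, in which the second equivalent of base deprotonates the 1,3-diketone as it forms and so prevents double acylation, while the low temperature leaves the aryl fluoride and the silyl ether untouched.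

Step 6
Reactants: 11 1-[2',6'-bis(benzyloxy)-2-fluoro-4,6-dimethoxy-4'-(triisopropylsilyloxy)-[1,1'-biphenyl]-3-yl]-3-[4-(benzyloxy)phenyl]propane-1,3-dione
Product: 13 2-[4-(benzyloxy)phenyl]-8-[2,6-bis(benzyloxy)-4-hydroxyphenyl]-5,7-dimethoxy-4H-chromen-4-one, via silyl ether flavone 12 (not isolated)
Conditions: K2CO3 (3 equiv), dry DMF, 100 °C; then H2O, 60 °C
Reagents that add atoms: none
Why: Deprotonation by K2CO3 gives the chelated enolate of the 1,3-diketone, whose remote oxygen attacks the fluorinated ring carbon (the future C8a''); the negative charge of the sigma adduct is taken up by the neighbouring aryl ketone, and expulsion of fluoride restores aromaticity (SNAr by addition–elimination). The closest known reaction is the base-mediated cyclisation of 1-(2-fluoroaryl)-1,3-diketones to flavones. Ring C'' closes in a six-membered exo mode at the arene carbon (6-exo-trig addition, then elimination), and only the O1''–C8a'' bond is formed. No stereocentre is created. The step needs site selectivity between the two carbons ortho to the acyl group: fluorine makes its carbon the more electrophilic one and is a far better nucleofuge than methoxide, the two methoxy groups are meta to the reacting carbon and act only inductively, and the only leaving group sits between the biaryl carbon and the acyl carbon, so the 8''-linkage is fixed. The fluoride set free, with carbonate in wet DMF, should then cleave the aryl silyl ether and uncover the para phenol.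

Step 7
Reactants: 13 2-[4-(benzyloxy)phenyl]-8-[2,6-bis(benzyloxy)-4-hydroxyphenyl]-5,7-dimethoxy-4H-chromen-4-one
Product: 14 2-[4-(benzyloxy)phenyl]-8-[2,6-bis(benzyloxy)-4-hydroxy-3-iodophenyl]-5,7-dimethoxy-4H-chromen-4-one
Conditions: NIS (1.0 equiv), DMF, 0 °C
Reagents that add atoms: N-iodosuccinimide, O=C1CCC(=O)N1I
Why: Electrophilic aromatic iodination ortho to the free phenol, whose ring is by far the most electron-rich arene in the molecule and whose two open positions are equivalent (enantiotopic), so one equivalent of NIS should give a single mono-iodide.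

Step 8
Reactants: 14 2-[4-(benzyloxy)phenyl]-8-[2,6-bis(benzyloxy)-4-hydroxy-3-iodophenyl]-5,7-dimethoxy-4H-chromen-4-one; 15 1-ethynyl-4-methoxybenzene
Product: 17 5,7-bis(benzyloxy)-6-{2-[4-(benzyloxy)phenyl]-5,7-dimethoxy-4-oxo-4H-chromen-8-yl}-2-(4-methoxyphenyl)-4H-chromen-4-one, via alkynone 16 (not isolated)
Conditions: CO (10 bar), PdCl2(dppf) (5 mol %), Et2NH, 100 °C
Reagents that add atoms: carbon monoxide, [C-]#[O+]
Why: Palladium-catalysed carbonylative annulation of an o-iodophenol with a terminal alkyne (carbonylative Sonogashira-type coupling, then cyclisation), in which oxidative addition to zerovalent palladium, CO insertion and alkynylation give the o-hydroxyaryl alkynone, diethylamine adds to the triple bond so that the phenol closes the pyranone and not the aurone, and only the para oxygen is free, so the acacetin unit must be 6-linked.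

Step 9
Reactants: 17 5,7-bis(benzyloxy)-6-{2-[4-(benzyloxy)phenyl]-5,7-dimethoxy-4-oxo-4H-chromen-8-yl}-2-(4-methoxyphenyl)-4H-chromen-4-one
Product: 18 5,7-dihydroxy-6-[5-hydroxy-2-(4-hydroxyphenyl)-7-methoxy-4-oxo-4H-chromen-8-yl]-2-(4-methoxyphenyl)-4H-chromen-4-one (CNP0290866.0)
Conditions: BCl3 (excess), C6HMe5, CH2Cl2, −78 °C to rt; MeOH, then aq work-up
Reagents that add atoms: none
Why: Lewis-acid ether cleavage, in which BCl3 with pentamethylbenzene as benzyl-cation scavenger should remove the three aryl benzyl ethers at low temperature and, on warming, the 5''-methyl ether through the six-membered boron chelate with the C4'' carbonyl, while the unchelated 7''- and 4'-methyl ethers are inert to BCl3.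

Compound list
1 | 1-fluoro-3,5-dimethoxybenzene | COc1cc(F)cc(OC)c1 | starting material
2 | 1-(2-fluoro-4,6-dimethoxyphenyl)ethan-1-one | CC(=O)c1c(F)cc(OC)cc1OC | intermediate
3 | 1-(3-bromo-2-fluoro-4,6-dimethoxyphenyl)ethan-1-one | CC(=O)c1c(F)c(Br)c(OC)cc1OC | intermediate
4 | 3,5-bis(benzyloxy)phenol | Oc1cc(OCc2ccccc2)cc(OCc2ccccc2)c1 | starting material
5 | [3,5-bis(benzyloxy)phenoxy]triisopropylsilane | CC(C)[Si](Oc1cc(OCc2ccccc2)cc(OCc2ccccc2)c1)(C(C)C)C(C)C | intermediate
6 | [2,6-bis(benzyloxy)-4-(triisopropylsilyloxy)phenyl]lithium | [Li]c1c(OCc2ccccc2)cc(O[Si](C(C)C)(C(C)C)C(C)C)cc1OCc1ccccc1 | intermediate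
7 | [2,6-bis(benzyloxy)-4-(triisopropylsilyloxy)phenyl]zinc chloride | Cl[Zn]c1c(OCc2ccccc2)cc(O[Si](C(C)C)(C(C)C)C(C)C)cc1OCc1ccccc1 | intermediate
8 | 1-[2',6'-bis(benzyloxy)-2-fluoro-4,6-dimethoxy-4'-(triisopropylsilyloxy)-[1,1'-biphenyl]-3-yl]ethan-1-one | CC(=O)c1c(F)c(-c2c(OCc3ccccc3)cc(O[Si](C(C)C)(C(C)C)C(C)C)cc2OCc2ccccc2)c(OC)cc1OC | intermediate
9 | 4-(benzyloxy)benzoyl chloride | O=C(Cl)c1ccc(OCc2ccccc2)cc1 | starting material
10 | lithium enolate of 8 | [Li]OC(=C)c1c(F)c(-c2c(OCc3ccccc3)cc(O[Si](C(C)C)(C(C)C)C(C)C)cc2OCc2ccccc2)c(OC)cc1OC | intermediate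
11 | 1-[2',6'-bis(benzyloxy)-2-fluoro-4,6-dimethoxy-4'-(triisopropylsilyloxy)-[1,1'-biphenyl]-3-yl]-3-[4-(benzyloxy)phenyl]propane-1,3-dione | COc1cc(OC)c(C(=O)CC(=O)c2ccc(OCc3ccccc3)cc2)c(F)c1-c1c(OCc2ccccc2)cc(O[Si](C(C)C)(C(C)C)C(C)C)cc1OCc1ccccc1 | intermediate
12 | 2-[4-(benzyloxy)phenyl]-8-[2,6-bis(benzyloxy)-4-(triisopropylsilyloxy)phenyl]-5,7-dimethoxy-4H-chromen-4-one | COc1cc(OC)c2c(=O)cc(-c3ccc(OCc4ccccc4)cc3)oc2c1-c1c(OCc2ccccc2)cc(O[Si](C(C)C)(C(C)C)C(C)C)cc1OCc1ccccc1 | intermediate
13 | 2-[4-(benzyloxy)phenyl]-8-[2,6-bis(benzyloxy)-4-hydroxyphenyl]-5,7-dimethoxy-4H-chromen-4-one | COc1cc(OC)c2c(=O)cc(-c3ccc(OCc4ccccc4)cc3)oc2c1-c1c(OCc2ccccc2)cc(O)cc1OCc1ccccc1 | intermediate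
14 | 2-[4-(benzyloxy)phenyl]-8-[2,6-bis(benzyloxy)-4-hydroxy-3-iodophenyl]-5,7-dimethoxy-4H-chromen-4-one | COc1cc(OC)c2c(=O)cc(-c3ccc(OCc4ccccc4)cc3)oc2c1-c1c(OCc2ccccc2)c(I)c(O)cc1OCc1ccccc1 | intermediate
15 | 1-ethynyl-4-methoxybenzene | C#Cc1ccc(OC)cc1 | starting material
16 | 2-[4-(benzyloxy)phenyl]-8-{2,6-bis(benzyloxy)-4-hydroxy-3-[3-(4-methoxyphenyl)prop-2-ynoyl]phenyl}-5,7-dimethoxy-4H-chromen-4-one | COc1ccc(C#CC(=O)c2c(O)cc(OCc3ccccc3)c(-c3c(OC)cc(OC)c4c(=O)cc(-c5ccc(OCc6ccccc6)cc5)oc34)c2OCc2ccccc2)cc1 | intermediate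
17 | 5,7-bis(benzyloxy)-6-{2-[4-(benzyloxy)phenyl]-5,7-dimethoxy-4-oxo-4H-chromen-8-yl}-2-(4-methoxyphenyl)-4H-chromen-4-one | COc1ccc(-c2cc(=O)c3c(OCc4ccccc4)c(-c4c(OC)cc(OC)c5c(=O)cc(-c6ccc(OCc7ccccc7)cc6)oc45)c(OCc4ccccc4)cc3o2)cc1 | intermediate
18 | 5,7-dihydroxy-6-[5-hydroxy-2-(4-hydroxyphenyl)-7-methoxy-4-oxo-4H-chromen-8-yl]-2-(4-methoxyphenyl)-4H-chromen-4-one (CNP0290866.0) | COc1ccc(-c2cc(=O)c3c(O)c(-c4c(OC)cc(O)c5c(=O)cc(-c6ccc(O)cc6)oc45)c(O)cc3o2)cc1 | target

Total steps: 9. Longest linear sequence: 8 steps (1 → 2 → 3 → 8 → 11 → 13 → 14 → 17 → 18; steps 1, 2, 4, 5, 6, 7, 8 and 9).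

Steps most likely to fail

Step 6. Attack of the enolate oxygen on the crowded, electron-rich fluoroarene may be slower than retro-Claisen cleavage of the diketone by traces of hydroxide. The fallback closes ring C'' from a phenol before the biaryl bond is made. It sets out from 9 and from 5 (through 7) and comes back at 12. Commercial 1-(2-hydroxy-4,6-dimethoxyphenyl)ethan-1-one would be iodinated ortho to the hydroxyl group (NIS, DMF) to 1-(2-hydroxy-3-iodo-4,6-dimethoxyphenyl)ethan-1-one F1. Its dianion (LiN(SiMe3)2, THF, −78 °C) would be C-acylated with 9 in a Baker–Venkataraman-type step to 1-[4-(benzyloxy)phenyl]-3-(2-hydroxy-3-iodo-4,6-dimethoxyphenyl)propane-1,3-dione F2. Acid-catalysed cyclodehydration (TsOH, toluene, reflux) would give 2-[4-(benzyloxy)phenyl]-8-iodo-5,7-dimethoxy-4H-chromen-4-one F3. Negishi coupling of F3 with the arylzinc chloride 7, made from 5 as in step 4, should give 12, which is desilylated to 13 with wet K2CO3 and KF in DMF.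

Step 4. Transmetalation and reductive elimination at an axis with four ortho substituents may be slow, so that protonation of the arylzinc reagent and reduction of the bromide take over. The fallback reverses the roles of the partners in a Suzuki–Miyaura coupling, putting the more hindered ring on the electrophile side. It sets out from 5 (through 6) and from 3 and comes back at 8. The aryllithium 6 would be quenched with I2 to [3,5-bis(benzyloxy)-4-iodophenoxy]triisopropylsilane F4. Bromide 3 would undergo Miyaura borylation (B2pin2, PdCl2(dppf), KOAc, dioxane, 90 °C) to 1-[2-fluoro-4,6-dimethoxy-3-(4,4,5,5-tetramethyl-1,3,2-dioxaborolan-2-yl)phenyl]ethan-1-one F5. Coupling of F4 with F5 (Pd(OAc)2, SPhos, K3PO4, toluene–H2O, 100 °C) should give 8.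

Step 8. The alkynone may close in the five-membered exo mode to an aurone, or alkynylation may outrun CO insertion and lead on to a benzofuran. The fallback builds the pyranone stepwise through an o-hydroxyaryl methyl ketone. It sets out from 14 and comes back at 17. Stille coupling of 14 with Bu3Sn(C(OEt)=CH2) (Pd(PPh3)4, toluene, 100 °C) would give the enol ether 2-[4-(benzyloxy)phenyl]-8-[2,6-bis(benzyloxy)-3-(1-ethoxyethenyl)-4-hydroxyphenyl]-5,7-dimethoxy-4H-chromen-4-one F6. Hydrolysis with dilute HCl would give the methyl ketone 8-[3-acetyl-2,6-bis(benzyloxy)-4-hydroxyphenyl]-2-[4-(benzyloxy)phenyl]-5,7-dimethoxy-4H-chromen-4-one F7. Baker–Venkataraman-type acylation of its dianion with 4-methoxybenzoyl chloride (LiN(SiMe3)2, THF, −78 °C) would give the diketone 1-{2,4-bis(benzyloxy)-3-{2-[4-(benzyloxy)phenyl]-5,7-dimethoxy-4-oxo-4H-chromen-8-yl}-6-hydroxyphenyl}-3-(4-methoxyphenyl)propane-1,3-dione F8. Cyclodehydration of F8 (TsOH, toluene, 90 °C) can only use the free para oxygen and should give 17.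

Further compounds
F1 | step 6 | 1-(2-hydroxy-3-iodo-4,6-dimethoxyphenyl)ethan-1-one | CC(=O)c1c(O)c(I)c(OC)cc1OC
F2 | step 6 | 1-[4-(benzyloxy)phenyl]-3-(2-hydroxy-3-iodo-4,6-dimethoxyphenyl)propane-1,3-dione | COc1cc(OC)c(C(=O)CC(=O)c2ccc(OCc3ccccc3)cc2)c(O)c1I
F3 | step 6 | 2-[4-(benzyloxy)phenyl]-8-iodo-5,7-dimethoxy-4H-chromen-4-one | COc1cc(OC)c2c(=O)cc(-c3ccc(OCc4ccccc4)cc3)oc2c1I
F4 | step 4 | [3,5-bis(benzyloxy)-4-iodophenoxy]triisopropylsilane | CC(C)[Si](Oc1cc(OCc2ccccc2)c(I)c(OCc2ccccc2)c1)(C(C)C)C(C)C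
F5 | step 4 | 1-[2-fluoro-4,6-dimethoxy-3-(4,4,5,5-tetramethyl-1,3,2-dioxaborolan-2-yl)phenyl]ethan-1-one | CC(=O)c1c(F)c(B2OC(C)(C)C(C)(C)O2)c(OC)cc1OC
F6 | step 8 | 2-[4-(benzyloxy)phenyl]-8-[2,6-bis(benzyloxy)-3-(1-ethoxyethenyl)-4-hydroxyphenyl]-5,7-dimethoxy-4H-chromen-4-one | CCOC(=C)c1c(O)cc(OCc2ccccc2)c(-c2c(OC)cc(OC)c3c(=O)cc(-c4ccc(OCc5ccccc5)cc4)oc23)c1OCc1ccccc1
F7 | step 8 | 8-[3-acetyl-2,6-bis(benzyloxy)-4-hydroxyphenyl]-2-[4-(benzyloxy)phenyl]-5,7-dimethoxy-4H-chromen-4-one | CC(=O)c1c(O)cc(OCc2ccccc2)c(-c2c(OC)cc(OC)c3c(=O)cc(-c4ccc(OCc5ccccc5)cc4)oc23)c1OCc1ccccc1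
F8 | step 8 | 1-{2,4-bis(benzyloxy)-3-{2-[4-(benzyloxy)phenyl]-5,7-dimethoxy-4-oxo-4H-chromen-8-yl}-6-hydroxyphenyl}-3-(4-methoxyphenyl)propane-1,3-dione | COc1ccc(C(=O)CC(=O)c2c(O)cc(OCc3ccccc3)c(-c3c(OC)cc(OC)c4c(=O)cc(-c5ccc(OCc6ccccc6)cc5)oc34)c2OCc2ccccc2)cc1
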